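The route rests on the O–C10 bond of the 3(2H)-furanone (ring O, C3, C2, C1, C10; germacrane numbering). C10 is a quaternary ether carbon flanked by the C1 ketone and the C9 methylene, the exact pattern left by a [2,3] shift of an allyl oxonium ylide. In one operation a copper carbenoid at C10, made from an α-methyl diazoketone, is captured by the allyl ether oxygen on C3 (five-membered ring closure through O–C10) and the allyl group moves from oxygen to C10. This relays the sacrificial C3 stereocentre to C10 and delivers C9–C8. The precursor is an acyclic β-allyloxy diazoketone. Chromium-mediated allylation later closes the ten-membered ring.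

Key step: step 13

Remark: germacrane numbering is used throughout (C1 ketone, C2=C3, C4 bearing C15, C6 lactone carbinol, C7, C8 ester carbinol, C9, C10 bearing C14, C11–C13 methylene lactone); PMB = 4-methoxybenzyl, TBS = tert-butyldimethylsilyl.

Remark: the chromium allylation of step 17 is assumed to follow the closed chair transition state usual for allylchromium reagents (7,8-anti), which is why the angelate is introduced with inversion. Reagents given only by name and SMILES (PMB chloromethyl ether, the silyl ketene acetal, the allyl imidate, N-ethyl-N-nitrosourea) are taken as purchasable.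

Step 1
Reactants: 1 (S)-5-(hydroxymethyl)dihydrofuran-2(3H)-one
Product: 3 (S)-5-vinyldihydrofuran-2(3H)-one, via lactone aldehyde 2 (not isolated)
Conditions: Dess–Martin periodinane, CH2Cl2, 0 °C to rt; filtration, evaporation; then Ph3P=CH2 (from Ph3PCH3Br and KN(SiMe3)2), THF, −78 to 0 °C
Reagents that add atoms: methylenetriphenylphosphorane, C=P(c1ccccc1)(c1ccccc1)c1ccccc1 (made from methyltriphenylphosphonium bromide, C[P+](c1ccccc1)(c1ccccc1)c1ccccc1.[Br-])
Why: Dess–Martin oxidation gives the aldehyde under non-basic conditions and Wittig methylenation at low temperature converts it to the vinyl group before the α-oxygenated centre can epimerise, so the (S) centre of 1 is carried through unchanged.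

Step 2
Reactants: 3 (S)-5-vinyldihydrofuran-2(3H)-one
Product: 4 (3S,5S)-3-[(PMB-oxy)methyl]-5-vinyldihydrofuran-2(3H)-one
Conditions: LiN(iPr)2, THF, −78 °C; then 4-methoxybenzyl chloromethyl ether, −78 to −40 °C
Reagents that add atoms: 4-methoxybenzyl chloromethyl ether, COc1ccc(COCCl)cc1
Why: Enolate alkylation of a γ-substituted butyrolactone takes place on the face opposite the γ-vinyl group, which should set C4 as the 3,5-trans lactone (substrate control).

Step 3
Reactants: 4 (3S,5S)-3-[(PMB-oxy)methyl]-5-vinyldihydrofuran-2(3H)-one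
Product: 5 (2S,4S)-4-hydroxy-N-methoxy-N-methyl-2-[(PMB-oxy)methyl]hex-5-enamide
Conditions: MeNH(OMe)·HCl, AlMe3, CH2Cl2, 0 °C to rt; aqueous work-up; used at once
Reagents that add atoms: N,O-dimethylhydroxylamine hydrochloride, CNOC.Cl
Why: Weinreb aminolysis by the aluminium amide opens the lactone without enolising C4 and frees the C6 hydroxyl, with no stereocentre touched.

Step 4
Reactants: 6 ethyl 2-(hydroxymethyl)acrylate
Product: 7 ethyl 2-[(TBS-oxy)methyl]acrylate
Conditions: TBSCl, imidazole, CH2Cl2, 0 °C to rt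
Reagents that add atoms: tert-butyldimethylsilyl chloride, CC(C)(C)[Si](C)(C)Cl
Why: Standard silylation (silyl ether formation) masks the allylic alcohol that later becomes the allylic bromide.

Step 5
Reactants: 7 ethyl 2-[(TBS-oxy)methyl]acrylate
Product: 8 2-[(TBS-oxy)methyl]acrylic acid
Conditions: LiOH, THF/H2O, 0 °C; then 1 M HCl to pH 4
Reagents that add atoms: lithium hydroxide, [Li+].[OH-]
Why: Saponification of the ethyl ester gives the free acid for the Mitsunobu coupling while the primary silyl ether survives the mild hydroxide.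

Step 6
Reactants: 5 (2S,4S)-4-hydroxy-N-methoxy-N-methyl-2-[(PMB-oxy)methyl]hex-5-enamide; 8 2-[(TBS-oxy)methyl]acrylic acid
Product: 9 (3R,5S)-6-[methoxy(methyl)amino]-6-oxo-5-[(PMB-oxy)methyl]hex-1-en-3-yl 2-[(TBS-oxy)methyl]acrylate
Conditions: PPh3, DIAD, THF, 0 °C to rt
Reagents that add atoms: none
Why: Mitsunobu esterification displaces the activated secondary allylic oxygen by the carboxylate in an SN2 manner, so C6 is inverted to the (R) configuration required for the 6,12-lactone while the metathesis partner is attached.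

Step 7
Reactants: 9 (3R,5S)-6-[methoxy(methyl)amino]-6-oxo-5-[(PMB-oxy)methyl]hex-1-en-3-yl 2-[(TBS-oxy)methyl]acrylate
Product: 10 (S)-N-methoxy-N-methyl-2-[(PMB-oxy)methyl]-3-{(R)-4-[(TBS-oxy)methyl]-5-oxo-2,5-dihydrofuran-2-yl}propanamide
Conditions: second-generation Grubbs catalyst RuCl2(=CHPh)(PCy3)(C21H26N2) (5 mol %), toluene, 80 °C
Reagents that add atoms: none
Why: Ring-closing metathesis joins the vinyl group to the 2-substituted acrylate with loss of ethylene and should give the trisubstituted butenolide, the five-membered ring being the only one open to the two alkenes.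

Step 8
Reactants: 10 (S)-N-methoxy-N-methyl-2-[(PMB-oxy)methyl]-3-{(R)-4-[(TBS-oxy)methyl]-5-oxo-2,5-dihydrofuran-2-yl}propanamide
Product: 11 (S)-2-[(PMB-oxy)methyl]-3-{(R)-4-[(TBS-oxy)methyl]-5-oxo-2,5-dihydrofuran-2-yl}propanal
Conditions: Cp2Zr(H)Cl, THF, rt; aqueous work-up; used crude
Reagents that add atoms: none
Why: Amide reduction with the Schwartz reagent stops at the aldehyde oxidation level through a zirconium hemiaminal and is selective for the amide over the lactone.

Step 9
Reactants: 11 (S)-2-[(PMB-oxy)methyl]-3-{(R)-4-[(TBS-oxy)methyl]-5-oxo-2,5-dihydrofuran-2-yl}propanal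
Product: 12 methyl (3R,4S)-3-hydroxy-4-[(PMB-oxy)methyl]-5-{(R)-4-[(TBS-oxy)methyl]-5-oxo-2,5-dihydrofuran-2-yl}pentanoate
Conditions: MgBr2·OEt2, CH2Cl2, −78 °C; then (1-methoxyvinyloxy)trimethylsilane, −78 to −30 °C; citric acid work-up
Reagents that add atoms: (1-methoxyvinyloxy)trimethylsilane, COC(=C)O[Si](C)(C)C
Why: Chelation-controlled Mukaiyama aldol addition: MgBr2 ties the aldehyde oxygen to the PMB ether oxygen, the ketene acetal attacks the chelate anti to the C5 branch, and the new C3 centre should therefore be (R) (hydroxyl syn to the C15 arm in the C2–C5 zigzag).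

Step 10
Reactants: 12 methyl (3R,4S)-3-hydroxy-4-[(PMB-oxy)methyl]-5-{(R)-4-[(TBS-oxy)methyl]-5-oxo-2,5-dihydrofuran-2-yl}pentanoate
Product: 13 methyl (3R,4S)-3-(allyloxy)-4-[(PMB-oxy)methyl]-5-{(R)-4-[(TBS-oxy)methyl]-5-oxo-2,5-dihydrofuran-2-yl}pentanoate
Conditions: allyl 2,2,2-trichloroacetimidate, TfOH (cat.), cyclohexane/CH2Cl2, 0 °C
Reagents that add atoms: allyl 2,2,2-trichloroacetimidate, C=CCOC(=N)C(Cl)(Cl)Cl
Why: Acid-catalysed imidate O-alkylation allylates the β-hydroxy ester without the retro-aldol cleavage or elimination that a basic Williamson etherification would invite.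

Step 11
Reactants: 13 methyl (3R,4S)-3-(allyloxy)-4-[(PMB-oxy)methyl]-5-{(R)-4-[(TBS-oxy)methyl]-5-oxo-2,5-dihydrofuran-2-yl}pentanoate
Product: 14 (3R,4S)-3-(allyloxy)-4-[(PMB-oxy)methyl]-5-{(R)-4-[(TBS-oxy)methyl]-5-oxo-2,5-dihydrofuran-2-yl}pentanoic acid
Conditions: Me3SnOH, ClCH2CH2Cl, 70 °C; then dilute HCl wash
Reagents that add atoms: trimethyltin hydroxide, C[Sn](C)(C)O
Why: Neutral ester hydrolysis with Me3SnOH should cleave the methyl ester selectively, avoiding β-elimination of the allyloxy group and base-induced damage to the butenolide.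

Step 12
Reactants: 14 (3R,4S)-3-(allyloxy)-4-[(PMB-oxy)methyl]-5-{(R)-4-[(TBS-oxy)methyl]-5-oxo-2,5-dihydrofuran-2-yl}pentanoic acid
Product: 16 (5R,6S)-5-(allyloxy)-2-diazo-6-[(PMB-oxy)methyl]-7-{(R)-4-[(TBS-oxy)methyl]-5-oxo-2,5-dihydrofuran-2-yl}heptan-3-one, via acid chloride 15 (not isolated)
Conditions: 1-chloro-N,N,2-trimethylprop-1-en-1-amine, CH2Cl2, 0 °C; then CH3CHN2 (from N-ethyl-N-nitrosourea and KOH), Et2O, −20 °C
Reagents that add atoms: diazoethane, CC=[N+]=[N-]; 1-chloro-N,N,2-trimethylprop-1-en-1-amine, CC(C)=C(Cl)N(C)C (gives the chlorine of 15 only)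
Why: Acylation of a diazoalkane by an acid chloride (the first stage of the Arndt–Eistert sequence) gives the α-methyl α-diazoketone; the neutral chloroenamine avoids acid, and the acylation at −20 °C should outrun dipolar addition of diazoethane to the butenolide.

Step 13
Reactants: 16 (5R,6S)-5-(allyloxy)-2-diazo-6-[(PMB-oxy)methyl]-7-{(R)-4-[(TBS-oxy)methyl]-5-oxo-2,5-dihydrofuran-2-yl}heptan-3-one
Product: 18 (2S,5R)-2-allyl-2-methyl-5-{(S)-1-(PMB-oxy)-3-[(R)-4-[(TBS-oxy)methyl]-5-oxo-2,5-dihydrofuran-2-yl]propan-2-yl}dihydrofuran-3(2H)-one, via oxonium ylide 17 (not isolated)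
Conditions: Cu(hfacac)2 (5 mol %), CH2Cl2, reflux, slow addition of 16
Reagents that add atoms: none
Why: Cu(hfacac)2 extrudes N2 from 16 and the resulting electrophilic copper-bound carbene at C10 is attacked by a lone pair of the allyl ether oxygen on C3, which forms the O–C10 bond and closes the five-membered ring (oxygen onto the carbene carbon, 5-exo mode) as the cyclic oxonium ylide 17. The ylide then undergoes a concerted, suprafacial [2,3]-sigmatropic shift in which the allyl terminus bonds to C10 as the O–allyl bond breaks, so that the furanone oxygen bridge, the quaternary carbon and the C9–C8 unit arise together. The closest known reaction type is the copper-catalysed tandem oxonium ylide formation and [2,3] rearrangement of allyl ethers of β-hydroxy diazoketones to 2,5-trans tetrahydrofuran-3-ones. The only new stereocentre, C10, is controlled by C3: in the ylide the O-allyl group sits trans to the C4 branch and is delivered to the same face of C10, which should give the (10S) centre with the allyl group trans and the methyl group cis to that branch. The step needs chemoselectivity for ylide formation over 1,2-hydride migration of the α-methyl carbene (vinyl ketone), over attack by the more remote PMB ether oxygen and over C–H insertion; the favourable five-membered ylide ring, the electrophilic copper catalyst and slow addition at low concentration are meant to secure it.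

Step 14
Reactants: 18 (2S,5R)-2-allyl-2-methyl-5-{(S)-1-(PMB-oxy)-3-[(R)-4-[(TBS-oxy)methyl]-5-oxo-2,5-dihydrofuran-2-yl]propan-2-yl}dihydrofuran-3(2H)-one
Product: 19 (S)-2-allyl-2-methyl-5-{(S)-1-(PMB-oxy)-3-[(R)-4-[(TBS-oxy)methyl]-5-oxo-2,5-dihydrofuran-2-yl]propan-2-yl}furan-3(2H)-one
Conditions: IBX, 4-methoxypyridine N-oxide, DMSO, 25 °C
Reagents that add atoms: none
Why: IBX dehydrogenation (oxidation of the enol to the enone) can only engage C2–C3 because C10 is quaternary, so it should give the vinylogous ester of the furanone and remove the C3 centre once its relay is done.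

Step 15
Reactants: 19 (S)-2-allyl-2-methyl-5-{(S)-1-(PMB-oxy)-3-[(R)-4-[(TBS-oxy)methyl]-5-oxo-2,5-dihydrofuran-2-yl]propan-2-yl}furan-3(2H)-one
Product: 20 (S)-2-allyl-5-{(S)-3-[(R)-4-(bromomethyl)-5-oxo-2,5-dihydrofuran-2-yl]-1-(PMB-oxy)propan-2-yl}-2-methylfuran-3(2H)-one
Conditions: PPh3Br2, CH2Cl2, 0 °C to rt
Reagents that add atoms: triphenylphosphine dibromide, BrP(Br)(c1ccccc1)(c1ccccc1)c1ccccc1
Why: Triphenylphosphine dibromide exchanges the primary allylic silyl ether for bromide (silyl ether to bromide conversion through an alkoxyphosphonium ion) without base.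

Step 16
Reactants: 20 (S)-2-allyl-5-{(S)-3-[(R)-4-(bromomethyl)-5-oxo-2,5-dihydrofuran-2-yl]-1-(PMB-oxy)propan-2-yl}-2-methylfuran-3(2H)-one
Product: 21 2-[(S)-5-{(S)-3-[(R)-4-(bromomethyl)-5-oxo-2,5-dihydrofuran-2-yl]-1-(PMB-oxy)propan-2-yl}-2-methyl-3-oxo-2,3-dihydrofuran-2-yl]acetaldehyde
Conditions: OsO4 (cat.), NaIO4, THF/pH 7 buffer, 0 °C to rt
Reagents that add atoms: sodium periodate, [Na+].[O-]I(=O)(=O)=O (the aldehyde oxygen arrives by way of OsO4)
Why: Johnson–Lemieux oxidative cleavage: OsO4 should select the isolated terminal alkene over the two electron-poor ring alkenes and periodate cleaves the diol to the C8 aldehyde at neutral pH, which keeps the β-oxygenated aldehyde from retro-Michael opening at C10.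

Step 17
Reactants: 21 2-[(S)-5-{(S)-3-[(R)-4-(bromomethyl)-5-oxo-2,5-dihydrofuran-2-yl]-1-(PMB-oxy)propan-2-yl}-2-methyl-3-oxo-2,3-dihydrofuran-2-yl]acetaldehyde
Product: 22 (4S,6R,7R,8S,10S)-8-hydroxy-15-(PMB-oxy)-1-oxo-3,10-epoxygermacra-2,11(13)-dien-12,6-olide (8α-alcohol)
Conditions: CrCl2 (excess), THF, rt, high dilution, slow addition of 21; aqueous work-up
Reagents that add atoms: none
Why: Nozaki–Hiyama-type allylation: CrCl2 converts the allylic bromide into an allylchromium reagent that adds through C7 to the tethered aldehyde, anti to the C5 branch on the butenolide (trans lactone, C7) and through the closed chair transition state with C9 equatorial (7,8-anti, the 8α-alcohol), closing the ten-membered ring and unveiling the exocyclic methylene.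

Step 18
Reactants: 22 (4S,6R,7R,8S,10S)-8-hydroxy-15-(PMB-oxy)-1-oxo-3,10-epoxygermacra-2,11(13)-dien-12,6-olide; 23 angelic acid, (Z)-2-methylbut-2-enoic acid
Product: 24 (4S,6R,7S,8R,10S)-8-[(Z)-2-methylbut-2-enoyloxy]-15-(PMB-oxy)-1-oxo-3,10-epoxygermacra-2,11(13)-dien-12,6-olide
Conditions: PPh3, DIAD, toluene, 0 °C to rt
Reagents that add atoms: none
Why: Mitsunobu esterification attaches the angelate with SN2 inversion at C8 to give the 8β (8R) ester; the acid is never activated at carbon, so its (Z) geometry should persist, and H7 is syn to the leaving oxygen, which disfavours anti elimination into conjugation.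

Step 19
Reactants: 24 (4S,6R,7S,8R,10S)-8-[(Z)-2-methylbut-2-enoyloxy]-15-(PMB-oxy)-1-oxo-3,10-epoxygermacra-2,11(13)-dien-12,6-olide
Product: 25 (4S,6R,7S,8R,10S)-8-[(Z)-2-methylbut-2-enoyloxy]-15-hydroxy-1-oxo-3,10-epoxygermacra-2,11(13)-dien-12,6-olide (CNP0108636.1)
Conditions: DDQ, CH2Cl2/pH 7 buffer, 0 °C
Reagents that add atoms: none
Why: Oxidative PMB cleavage with DDQ (hydride abstraction from the electron-rich benzyl ether and hydrolysis) should free the C15 alcohol without touching the enone, the methylene lactone or the angelate.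

Compound list

1 | (S)-5-(hydroxymethyl)dihydrofuran-2(3H)-one | OC[C@@H]1CCC(=O)O1 | starting material
2 | (S)-5-oxotetrahydrofuran-2-carbaldehyde (not isolated) | O=C[C@@H]1CCC(=O)O1 | intermediate
3 | (S)-5-vinyldihydrofuran-2(3H)-one | C=C[C@@H]1CCC(=O)O1 | intermediate
4 | (3S,5S)-3-{[(4-methoxybenzyl)oxy]methyl}-5-vinyldihydrofuran-2(3H)-one (3,5-trans) | C=C[C@@H]1C[C@@H](COCc2ccc(OC)cc2)C(=O)O1 | intermediate
5 | (2S,4S)-4-hydroxy-N-methoxy-2-{[(4-methoxybenzyl)oxy]methyl}-N-methylhex-5-enamide | C=C[C@@H](O)C[C@@H](COCc1ccc(OC)cc1)C(=O)N(C)OC | intermediate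
6 | ethyl 2-(hydroxymethyl)acrylate | C=C(CO)C(=O)OCC | starting material
7 | ethyl 2-{[(tert-butyldimethylsilyl)oxy]methyl}acrylate | C=C(CO[Si](C)(C)C(C)(C)C)C(=O)OCC | intermediate
8 | 2-{[(tert-butyldimethylsilyl)oxy]methyl}acrylic acid | C=C(CO[Si](C)(C)C(C)(C)C)C(=O)O | intermediate
9 | (3R,5S)-6-[methoxy(methyl)amino]-5-{[(4-methoxybenzyl)oxy]methyl}-6-oxohex-1-en-3-yl 2-{[(tert-butyldimethylsilyl)oxy]methyl}acrylate | C=C[C@H](OC(=O)C(=C)CO[Si](C)(C)C(C)(C)C)C[C@@H](COCc1ccc(OC)cc1)C(=O)N(C)OC | intermediate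
10 | (S)-3-[(R)-4-{[(tert-butyldimethylsilyl)oxy]methyl}-5-oxo-2,5-dihydrofuran-2-yl]-N-methoxy-2-{[(4-methoxybenzyl)oxy]methyl}-N-methylpropanamide | CON(C)C(=O)[C@H](COCc1ccc(OC)cc1)C[C@H]1OC(=O)C(CO[Si](C)(C)C(C)(C)C)=C1 | intermediate
11 | (S)-3-[(R)-4-{[(tert-butyldimethylsilyl)oxy]methyl}-5-oxo-2,5-dihydrofuran-2-yl]-2-{[(4-methoxybenzyl)oxy]methyl}propanal | O=C[C@H](COCc1ccc(OC)cc1)C[C@H]1OC(=O)C(CO[Si](C)(C)C(C)(C)C)=C1 | intermediate
12 | methyl (3R,4S)-5-[(R)-4-{[(tert-butyldimethylsilyl)oxy]methyl}-5-oxo-2,5-dihydrofuran-2-yl]-3-hydroxy-4-{[(4-methoxybenzyl)oxy]methyl}pentanoate | COC(=O)C[C@@H](O)[C@H](COCc1ccc(OC)cc1)C[C@H]1OC(=O)C(CO[Si](C)(C)C(C)(C)C)=C1 | intermediate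
13 | methyl (3R,4S)-3-(allyloxy)-5-[(R)-4-{[(tert-butyldimethylsilyl)oxy]methyl}-5-oxo-2,5-dihydrofuran-2-yl]-4-{[(4-methoxybenzyl)oxy]methyl}pentanoate | COC(=O)C[C@@H](OCC=C)[C@H](COCc1ccc(OC)cc1)C[C@H]1OC(=O)C(CO[Si](C)(C)C(C)(C)C)=C1 | intermediate
14 | (3R,4S)-3-(allyloxy)-5-[(R)-4-{[(tert-butyldimethylsilyl)oxy]methyl}-5-oxo-2,5-dihydrofuran-2-yl]-4-{[(4-methoxybenzyl)oxy]methyl}pentanoic acid | OC(=O)C[C@@H](OCC=C)[C@H](COCc1ccc(OC)cc1)C[C@H]1OC(=O)C(CO[Si](C)(C)C(C)(C)C)=C1 | intermediate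
15 | (3R,4S)-3-(allyloxy)-5-[(R)-4-{[(tert-butyldimethylsilyl)oxy]methyl}-5-oxo-2,5-dihydrofuran-2-yl]-4-{[(4-methoxybenzyl)oxy]methyl}pentanoyl chloride (not isolated) | ClC(=O)C[C@@H](OCC=C)[C@H](COCc1ccc(OC)cc1)C[C@H]1OC(=O)C(CO[Si](C)(C)C(C)(C)C)=C1 | intermediate
16 | (5R,6S)-5-(allyloxy)-7-[(R)-4-{[(tert-butyldimethylsilyl)oxy]methyl}-5-oxo-2,5-dihydrofuran-2-yl]-2-diazo-6-{[(4-methoxybenzyl)oxy]methyl}heptan-3-one | CC(=[N+]=[N-])C(=O)C[C@@H](OCC=C)[C@H](COCc1ccc(OC)cc1)C[C@H]1OC(=O)C(CO[Si](C)(C)C(C)(C)C)=C1 | intermediate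
17 | (5R)-1-allyl-2-methyl-5-{(S)-1-[(4-methoxybenzyl)oxy]-3-[(R)-4-{[(tert-butyldimethylsilyl)oxy]methyl}-5-oxo-2,5-dihydrofuran-2-yl]propan-2-yl}-4,5-dihydrofuran-1-ium-3-olate, the oxonium ylide (not isolated) | CC1=C([O-])C[C@H]([C@H](COCc2ccc(OC)cc2)C[C@H]2OC(=O)C(CO[Si](C)(C)C(C)(C)C)=C2)[O+]1CC=C | intermediate
18 | (2S,5R)-2-allyl-2-methyl-5-{(S)-1-[(4-methoxybenzyl)oxy]-3-[(R)-4-{[(tert-butyldimethylsilyl)oxy]methyl}-5-oxo-2,5-dihydrofuran-2-yl]propan-2-yl}dihydrofuran-3(2H)-one | C=CC[C@]1(C)O[C@H](CC1=O)[C@H](COCc1ccc(OC)cc1)C[C@H]1OC(=O)C(CO[Si](C)(C)C(C)(C)C)=C1 | intermediate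
19 | (S)-2-allyl-2-methyl-5-{(S)-1-[(4-methoxybenzyl)oxy]-3-[(R)-4-{[(tert-butyldimethylsilyl)oxy]methyl}-5-oxo-2,5-dihydrofuran-2-yl]propan-2-yl}furan-3(2H)-one | C=CC[C@]1(C)OC(=CC1=O)[C@H](COCc1ccc(OC)cc1)C[C@H]1OC(=O)C(CO[Si](C)(C)C(C)(C)C)=C1 | intermediate
20 | (S)-2-allyl-5-{(S)-3-[(R)-4-(bromomethyl)-5-oxo-2,5-dihydrofuran-2-yl]-1-[(4-methoxybenzyl)oxy]propan-2-yl}-2-methylfuran-3(2H)-one | C=CC[C@]1(C)OC(=CC1=O)[C@H](COCc1ccc(OC)cc1)C[C@H]1OC(=O)C(CBr)=C1 | intermediate
21 | 2-[(S)-5-{(S)-3-[(R)-4-(bromomethyl)-5-oxo-2,5-dihydrofuran-2-yl]-1-[(4-methoxybenzyl)oxy]propan-2-yl}-2-methyl-3-oxo-2,3-dihydrofuran-2-yl]acetaldehyde | O=CC[C@]1(C)OC(=CC1=O)[C@H](COCc1ccc(OC)cc1)C[C@H]1OC(=O)C(CBr)=C1 | intermediate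
22 | (4S,6R,7R,8S,10S)-8-hydroxy-15-[(4-methoxybenzyl)oxy]-1-oxo-3,10-epoxygermacra-2,11(13)-dien-12,6-olide (8α-alcohol) | C=C1C(=O)O[C@@H]2C[C@@H](COCc4ccc(OC)cc4)C3=CC(=O)[C@](C)(C[C@H](O)[C@@H]12)O3 | intermediate
23 | angelic acid, (Z)-2-methylbut-2-enoic acid | C/C=C(/C)C(=O)O | starting material
24 | (4S,6R,7S,8R,10S)-8-[(Z)-2-methylbut-2-enoyloxy]-15-[(4-methoxybenzyl)oxy]-1-oxo-3,10-epoxygermacra-2,11(13)-dien-12,6-olide | C=C1C(=O)O[C@@H]2C[C@@H](COCc4ccc(OC)cc4)C3=CC(=O)[C@](C)(C[C@@H](OC(=O)/C(C)=C\C)[C@@H]12)O3 | intermediate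
25 | (4S,6R,7S,8R,10S)-8-[(Z)-2-methylbut-2-enoyloxy]-15-hydroxy-1-oxo-3,10-epoxygermacra-2,11(13)-dien-12,6-olide (CNP0108636.1) | C=C1C(=O)O[C@@H]2C[C@@H](CO)C3=CC(=O)[C@](C)(C[C@@H](OC(=O)/C(C)=C\C)[C@@H]12)O3 | target

Total step count: 19. Longest linear sequence: 17 steps (steps 1–3 and 6–19; steps 4 and 5 make acid 8).

Steps most likely to fail

Step 13. In the α-methyl carbene, 1,2-hydride migration to a vinyl ketone or C–H insertion may outrun capture by the ether oxygen, and a metal-bound ylide could erode the trans relay from C3 to C10. The fallback forms the same O–C10 bond by ionic O-alkylation; it sets out from aldehyde 11 and returns at furanone 19. Racemic 3-bromo-3-methylhex-5-en-2-one F1 (from 3-methylhex-5-en-2-one, NBS, cat. TsOH) is converted to its dibutylboron enolate (Bu2BOTf, iPr2NEt, CH2Cl2, −78 °C) and added to 11 to give the β-hydroxy ketone F2. Dess–Martin oxidation gives the α'-bromo 1,3-diketone F3, whose enol oxygen displaces the tertiary bromide (iPr2NEt, MeCN, rt) to close the furanone. This closure is known chemistry but is not stereocontrolled at C10, so 19 would have to be separated from its C10 epimer F4.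

Step 17. The allylchromium reagent may be protonated or couple intermolecularly instead of closing the strained bridged ten-membered ring, and the facial course at C7 or C8 may differ from the chair model. The fallback sets out from bromide 20 and returns at 24. Stannylation with (Bu3Sn)2 and Pd(PPh3)4 gives the allylstannane F5, and Johnson–Lemieux cleavage as in step 16 gives the stannyl aldehyde F6. BF3·OEt2 (CH2Cl2, −78 °C, high dilution) then triggers a Lewis acid allylstannane addition through an open antiperiplanar transition state, which should favour the 7,8-syn 8β-alcohol F7. Yamaguchi esterification with 23 (2,4,6-trichlorobenzoyl chloride, Et3N, then DMAP, toluene) gives 24 with retention, so step 18 is bypassed as well.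

Step 18. The alkoxyphosphonium ion at the hindered C8 may eliminate toward C9 or revert to alcohol instead of undergoing SN2 displacement, and the angelate may isomerise to the tiglate under phosphine catalysis. The fallback sets out from 22 and returns at 24. Dess–Martin oxidation gives the 8-ketone F8. Luche reduction (NaBH4, CeCl3·7H2O, MeOH, −78 °C) should deliver hydride from the less hindered α-face to give the 8β-alcohol, which is F7 of the preceding fallback. Yamaguchi esterification with 23 then gives 24.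

Further compounds

F1 | step 13 | 3-bromo-3-methylhex-5-en-2-one (racemic) | CC(=O)C(C)(Br)CC=C
F2 | step 13 | boron aldol adduct of F1 and 11 (β-hydroxy ketone, mixture at C3 and C10) | C=CCC(C)(Br)C(=O)CC(O)[C@H](COCc1ccc(OC)cc1)C[C@H]1OC(=O)C(CO[Si](C)(C)C(C)(C)C)=C1
F3 | step 13 | α'-bromo 1,3-diketone (mixture at C10) | C=CCC(C)(Br)C(=O)CC(=O)[C@H](COCc1ccc(OC)cc1)C[C@H]1OC(=O)C(CO[Si](C)(C)C(C)(C)C)=C1
F4 | step 13 | C10 epimer of 19 | C=CC[C@@]1(C)OC(=CC1=O)[C@H](COCc1ccc(OC)cc1)C[C@H]1OC(=O)C(CO[Si](C)(C)C(C)(C)C)=C1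
F5 | step 17 | allylstannane from 20 | C=CC[C@]1(C)OC(=CC1=O)[C@H](COCc1ccc(OC)cc1)C[C@H]1OC(=O)C(C[Sn](CCCC)(CCCC)CCCC)=C1
F6 | step 17 | stannyl aldehyde | O=CC[C@]1(C)OC(=CC1=O)[C@H](COCc1ccc(OC)cc1)C[C@H]1OC(=O)C(C[Sn](CCCC)(CCCC)CCCC)=C1
F7 | step 17 | 8β-alcohol (C8 epimer of 22) | C=C1C(=O)O[C@@H]2C[C@@H](COCc4ccc(OC)cc4)C3=CC(=O)[C@](C)(C[C@@H](O)[C@@H]12)O3
F8 | step 18 | 8-ketone from 22 | C=C1C(=O)O[C@@H]2C[C@@H](COCc4ccc(OC)cc4)C3=CC(=O)[C@](C)(CC(=O)[C@@H]12)O3
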